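**Strategy.** Numbering: lactone O1–C2(=O)–C3=C4–C5 with exocyclic carbon C6; ring A is the phenol ring on C4, ring B the brominated anisole ring on C6. Everything rests on cutting the endocyclic C3=C4 double bond: C3 is an acrylate-type CH and C4 an aryl-bearing vinylic carbon, so the bond maps onto two terminal alkenes. Ring-closing metathesis makes this bond and the five-membered lactone in one operation. Its precursor is the open-chain acrylate ester of a 2-aryl allylic alcohol whose carbinol carbon (future C5) carries the ring B benzyl group. C5=C6 is kept saturated until afterwards, when the γ-acidic C5–H and benzylic C6 allow dehydrogenation through the aromatic 2-silyloxyfuran.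

Key step: step 7

Assumption: every intermediate that is stereogenic at C5 is made and used as the racemate, because C5 is sp2 in the target and the Z C5=C6 alkene is its only stereoelement.

**Route**

Step 1
Reactants: 1 4'-hydroxyacetophenone
Product: 2 4'-(tert-butyldimethylsilyloxy)acetophenone
Conditions: TBSCl, imidazole, DMF, rt
Reagents that add atoms: tert-butyldimethylsilyl chloride (TBSCl), CC(C)(C)[Si](C)(C)Cl
Why: Imidazole-promoted O-silylation of the phenol, the only acidic site, should give an aryl silyl ether that tolerates the organolithium, acylation, metathesis and enol-silylation steps and is removed by fluoride at the end.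

Step 2
Reactants: 2 4'-(tert-butyldimethylsilyloxy)acetophenone
Product: 3 (E)-N'-{1-[4-(tert-butyldimethylsilyloxy)phenyl]ethylidene}-2,4,6-triisopropylbenzenesulfonohydrazide
Conditions: 2,4,6-(i-Pr)3C6H2SO2NHNH2, PPTS (cat.), MeCN, rt
Reagents that add atoms: 2,4,6-triisopropylbenzenesulfonyl hydrazide, CC(C)c1cc(C(C)C)c(S(=O)(=O)NN)c(C(C)C)c1
Why: Acid-catalysed hydrazone condensation of a methyl ketone should give the E isomer (sulfonamide nitrogen on the methyl side), the geometry needed for syn-directed deprotonation in step 5, and the weak acid spares the silyl ether.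

Step 3
Reactants: 4 (3-bromo-4-methoxyphenyl)acetic acid
Product: 5 2-(3-bromo-4-methoxyphenyl)ethanol
Conditions: BH3·THF, THF, 0 °C to rt; aq. work-up
Reagents that add atoms: none
Why: Borane reduction of a carboxylic acid through its acyloxyborane is chemoselective and should leave the aryl bromide and the aryl methyl ether untouched.

Step 4
Reactants: 5 2-(3-bromo-4-methoxyphenyl)ethanol
Product: 6 (3-bromo-4-methoxyphenyl)acetaldehyde
Conditions: Dess–Martin periodinane, CH2Cl2, 0 °C to rt
Reagents that add atoms: none
Why: Dess–Martin oxidation stops at the aldehyde under nearly neutral conditions, so the enolisable arylacetaldehyde never meets base and can be used at once without chromatography.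

Step 5
Reactants: 3 (E)-N'-{1-[4-(tert-butyldimethylsilyloxy)phenyl]ethylidene}-2,4,6-triisopropylbenzenesulfonohydrazide; 6 (3-bromo-4-methoxyphenyl)acetaldehyde
Product: 9 racemic 1-(3-bromo-4-methoxyphenyl)-3-[4-(tert-butyldimethylsilyloxy)phenyl]but-3-en-2-ol, via 1-arylvinyllithium 7 (not isolated), via 1-arylvinylcerium dichloride 8 (not isolated)
Conditions: 3 (1.3 equiv), n-BuLi (2.5 equiv), THF, −78 to 0 °C; anhydrous CeCl3 (1.4 equiv), −78 °C; then 6 (1.0 equiv), −78 °C; aq. NH4Cl
Reagents that add atoms: none
Why: Shapiro reaction followed by organocerium 1,2-addition: double deprotonation of 3 and loss of sulfinate and N2 give 7 with all n-BuLi consumed, transmetalation to the weakly basic 8 suppresses both enolisation of 6 and halogen–metal exchange at ring B, and the new carbinol centre (future C5) forms without facial bias as the racemate, which is harmless because it is erased in step 8.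

Step 6
Reactants: 9 racemic 1-(3-bromo-4-methoxyphenyl)-3-[4-(tert-butyldimethylsilyloxy)phenyl]but-3-en-2-ol; 10 acryloyl chloride
Product: 11 racemic 1-(3-bromo-4-methoxyphenyl)-3-[4-(tert-butyldimethylsilyloxy)phenyl]but-3-en-2-yl acrylate
Conditions: Et3N, DMAP (cat.), CH2Cl2, 0 °C
Reagents that add atoms: none
Why: DMAP-catalysed esterification (nucleophilic acyl substitution) of the only free hydroxyl group proceeds with retention at the carbinol carbon, and the low temperature limits acrylate polymerisation.

Step 7
Reactants: 11 racemic 1-(3-bromo-4-methoxyphenyl)-3-[4-(tert-butyldimethylsilyloxy)phenyl]but-3-en-2-yl acrylate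
Product: 12 racemic 5-(3-bromo-4-methoxybenzyl)-4-[4-(tert-butyldimethylsilyloxy)phenyl]furan-2(5H)-one
Conditions: second-generation Grubbs catalyst RuCl2(=CHPh)(PCy3)(SIMes) (5 mol%, second 5 mol% portion if needed), toluene (0.005 M), 80 °C, argon sparge
Reagents that add atoms: none
Why: Ring-closing olefin metathesis by the metallacyclobutane mechanism: the propagating ruthenium alkylidene exchanges with the unhindered acrylate CH2= terminus, the resulting ester-substituted carbene at C3 adds [2+2] to the electron-rich 1-arylvinyl group so that C3 bonds to C4 and ruthenium to the terminal CH2, and cycloreversion releases the butenolide and Ru=CH2, which carries the chain and accounts for the ethylene lost. The closest known reaction type is the closure of allylic acrylates bearing a 1,1-disubstituted alkene to 4-substituted furan-2(5H)-ones with N-heterocyclic-carbene ruthenium catalysts. The one ring formed is the five-membered lactone, closed by joining C3 and C4 across the three-atom C2–O1–C5 link with both carbons ending endocyclic, and heating populates the minor E rotamer about C2–O1 that brings the two alkenes within reach. No stereocentre is created, and the existing C5 centre is racemic and disappears in step 8. The selectivity required is cyclisation over intermolecular acrylate coupling, secured by high dilution, by sparging out ethylene and by the reluctance of both an acrylate and a 1,1-disubstituted styrene to homodimerise. The aryl bromide, methyl ether and silyl ether do not engage the catalyst, and the trisubstituted, conjugated product alkene is too hindered and electron-poor to re-enter the cycle.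

Step 8
Reactants: 12 racemic 5-(3-bromo-4-methoxybenzyl)-4-[4-(tert-butyldimethylsilyloxy)phenyl]furan-2(5H)-one
Product: 13 5-(3-bromo-4-methoxybenzyl)-2-(tert-butyldimethylsilyloxy)-4-[4-(tert-butyldimethylsilyloxy)phenyl]furan
Conditions: TBSOTf, Et3N, CH2Cl2, 0 °C; cold aq. NaHCO3 wash, used crude under argon
Reagents that add atoms: tert-butyldimethylsilyl trifluoromethanesulfonate (TBSOTf), CC(C)(C)[Si](C)(C)OS(=O)(=O)C(F)(F)F
Why: Soft enolisation: silylation of the lactone carbonyl oxygen acidifies the γ-hydrogen at C5, Et3N removes it and the gain of furan aromaticity drives 2-silyloxyfuran formation, while washing out excess silyl triflate keeps it from activating NBS toward rings A and B in step 9.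

Step 9
Reactants: 13 5-(3-bromo-4-methoxybenzyl)-2-(tert-butyldimethylsilyloxy)-4-[4-(tert-butyldimethylsilyloxy)phenyl]furan
Product: 15 (Z)-5-(3-bromo-4-methoxybenzylidene)-4-[4-(tert-butyldimethylsilyloxy)phenyl]furan-2(5H)-one, via 5-bromobutenolide 14 (not isolated)
Conditions: NBS (1.0 equiv), THF, −78 °C; then DBU, −78 °C to rt, dark
Reagents that add atoms: none
Why: Electrophilic halogenation of a 2-silyloxyfuran at its vinylogous terminus C5 should give the tertiary α-acyloxy bromide 14, and base-mediated dehydrobromination can only run toward the benzylic C6–H, the Z alkene being favoured in transition state and product alike because the E isomer would press ring B against ring A on C4.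

Step 10
Reactants: 15 (Z)-5-(3-bromo-4-methoxybenzylidene)-4-[4-(tert-butyldimethylsilyloxy)phenyl]furan-2(5H)-one
Product: 16 (Z)-5-(3-bromo-4-methoxybenzylidene)-4-(4-hydroxyphenyl)furan-2(5H)-one
Conditions: TBAF, AcOH, THF, 0 °C
Reagents that add atoms: none
Why: Fluoride-mediated desilylation is driven by Si–F bond formation, and the acetic acid buffer protonates the phenoxide at once so that the ylidene lactone and its Z geometry are not exposed to base.

**Compound list**

1 | 4'-hydroxyacetophenone | CC(=O)c1ccc(O)cc1 | starting material
2 | 4'-(tert-butyldimethylsilyloxy)acetophenone | CC(=O)c1ccc(O[Si](C)(C)C(C)(C)C)cc1 | intermediate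
3 | (E)-N'-{1-[4-(tert-butyldimethylsilyloxy)phenyl]ethylidene}-2,4,6-triisopropylbenzenesulfonohydrazide | C/C(=N\NS(=O)(=O)c1c(C(C)C)cc(C(C)C)cc1C(C)C)c1ccc(O[Si](C)(C)C(C)(C)C)cc1 | intermediate
4 | (3-bromo-4-methoxyphenyl)acetic acid | COc1ccc(CC(=O)O)cc1Br | starting material
5 | 2-(3-bromo-4-methoxyphenyl)ethanol | COc1ccc(CCO)cc1Br | intermediate
6 | (3-bromo-4-methoxyphenyl)acetaldehyde | COc1ccc(CC=O)cc1Br | intermediate
7 | 1-[4-(tert-butyldimethylsilyloxy)phenyl]vinyllithium (1-arylvinyllithium, not isolated) | [Li]C(=C)c1ccc(O[Si](C)(C)C(C)(C)C)cc1 | intermediate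
8 | dichloro{1-[4-(tert-butyldimethylsilyloxy)phenyl]vinyl}cerium (1-arylvinylcerium dichloride, not isolated) | Cl[Ce](Cl)C(=C)c1ccc(O[Si](C)(C)C(C)(C)C)cc1 | intermediate
9 | racemic 1-(3-bromo-4-methoxyphenyl)-3-[4-(tert-butyldimethylsilyloxy)phenyl]but-3-en-2-ol | COc1ccc(CC(O)C(=C)c2ccc(O[Si](C)(C)C(C)(C)C)cc2)cc1Br | intermediate
10 | acryloyl chloride | C=CC(=O)Cl | starting material
11 | racemic 1-(3-bromo-4-methoxyphenyl)-3-[4-(tert-butyldimethylsilyloxy)phenyl]but-3-en-2-yl acrylate | COc1ccc(CC(OC(=O)C=C)C(=C)c2ccc(O[Si](C)(C)C(C)(C)C)cc2)cc1Br | intermediate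
12 | racemic 5-(3-bromo-4-methoxybenzyl)-4-[4-(tert-butyldimethylsilyloxy)phenyl]furan-2(5H)-one | COc1ccc(CC2OC(=O)C=C2c2ccc(O[Si](C)(C)C(C)(C)C)cc2)cc1Br | intermediate
13 | 5-(3-bromo-4-methoxybenzyl)-2-(tert-butyldimethylsilyloxy)-4-[4-(tert-butyldimethylsilyloxy)phenyl]furan | COc1ccc(Cc2oc(O[Si](C)(C)C(C)(C)C)cc2-c2ccc(O[Si](C)(C)C(C)(C)C)cc2)cc1Br | intermediate
14 | racemic 5-bromo-5-(3-bromo-4-methoxybenzyl)-4-[4-(tert-butyldimethylsilyloxy)phenyl]furan-2(5H)-one (5-bromobutenolide, not isolated) | COc1ccc(CC2(Br)OC(=O)C=C2c2ccc(O[Si](C)(C)C(C)(C)C)cc2)cc1Br | intermediate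
15 | (Z)-5-(3-bromo-4-methoxybenzylidene)-4-[4-(tert-butyldimethylsilyloxy)phenyl]furan-2(5H)-one | COc1ccc(/C=C2\OC(=O)C=C2c2ccc(O[Si](C)(C)C(C)(C)C)cc2)cc1Br | intermediate
16 | (Z)-5-(3-bromo-4-methoxybenzylidene)-4-(4-hydroxyphenyl)furan-2(5H)-one | COc1ccc(/C=C2\OC(=O)C=C2c2ccc(O)cc2)cc1Br | target

**Totals**

Total step count: 10.
Longest linear sequence: 8 steps (steps 1, 2, 5–10). The branch through steps 3, 4, 5–10 is equally long.

**Steps most likely to fail**

Step 7. The hindered 1-arylvinyl group may engage too slowly. Decay of the short-lived ester-substituted carbene and intermolecular acrylate coupling would then outrun ring closure.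
- The fallback forms the same C3=C4 bond by an intramolecular Horner–Wadsworth–Emmons olefination. It sets out from alcohol 9.
- Esterification with diethylphosphonoacetic acid (DCC, DMAP, CH2Cl2) should give racemic 1-(3-bromo-4-methoxyphenyl)-3-[4-(tert-butyldimethylsilyloxy)phenyl]but-3-en-2-yl (diethoxyphosphoryl)acetate F1.
- Lemieux–Johnson cleavage of its only alkene (OsO4 cat., NaIO4, 2,6-lutidine, dioxane/H2O) should give the aryl ketone racemic 3-(3-bromo-4-methoxyphenyl)-1-[4-(tert-butyldimethylsilyloxy)phenyl]-1-oxopropan-2-yl (diethoxyphosphoryl)acetate F2.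
- Masamune–Roush conditions (LiCl, i-Pr2NEt, MeCN) should close the butenolide. The route is rejoined at 12.

Step 9. The electrophile may attack C3 instead of C5, or the electron-rich rings A and B. The tertiary bromide may also ionise and hydrolyse before HBr is lost.
- The fallback replaces halogenation and dehydrohalogenation by oxygenation and dehydration. It sets out from silyloxyfuran 13.
- Dimethyldioxirane (acetone/CH2Cl2, −78 °C) transfers oxygen to C5. After loss of the silyl group this should give racemic 5-(3-bromo-4-methoxybenzyl)-5-hydroxy-4-[4-(tert-butyldimethylsilyloxy)phenyl]furan-2(5H)-one F3.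
- Acid-catalysed dehydration (p-TsOH cat., toluene, 80 °C) then removes water toward C6 under thermodynamic control in favour of the Z alkene. The route is rejoined at 15.

Step 5. The hydrazone may convert incompletely into the alkenyl anion. Proton transfer from the enolisable aldehyde or residual halogen–metal exchange at ring B may also erode the coupling.
- The fallback is a Nozaki–Hiyama–Kishi coupling. It sets out from ketone 2 and uses aldehyde 6.
- Kinetic enolisation and triflation (KHMDS, PhNTf2, THF, −78 °C) should give 1-[4-(tert-butyldimethylsilyloxy)phenyl]vinyl trifluoromethanesulfonate F4.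
- F4 is then coupled with 6 using CrCl2 (excess) and NiCl2 (cat.) in DMF at rt.
- The alkenyl triflate should add oxidatively to zerovalent nickel much faster than the electron-rich aryl bromide. The non-basic organochromium reagent adds to the aldehyde without enolisation. The route is rejoined at 9.

**Further compounds**

F1 | step 7 | racemic 1-(3-bromo-4-methoxyphenyl)-3-[4-(tert-butyldimethylsilyloxy)phenyl]but-3-en-2-yl (diethoxyphosphoryl)acetate | COc1ccc(CC(OC(=O)CP(=O)(OCC)OCC)C(=C)c2ccc(O[Si](C)(C)C(C)(C)C)cc2)cc1Br
F2 | step 7 | racemic 3-(3-bromo-4-methoxyphenyl)-1-[4-(tert-butyldimethylsilyloxy)phenyl]-1-oxopropan-2-yl (diethoxyphosphoryl)acetate | COc1ccc(CC(OC(=O)CP(=O)(OCC)OCC)C(=O)c2ccc(O[Si](C)(C)C(C)(C)C)cc2)cc1Br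
F3 | step 9 | racemic 5-(3-bromo-4-methoxybenzyl)-5-hydroxy-4-[4-(tert-butyldimethylsilyloxy)phenyl]furan-2(5H)-one | COc1ccc(CC2(O)OC(=O)C=C2c2ccc(O[Si](C)(C)C(C)(C)C)cc2)cc1Br
F4 | step 5 | 1-[4-(tert-butyldimethylsilyloxy)phenyl]vinyl trifluoromethanesulfonate | C=C(OS(=O)(=O)C(F)(F)F)c1ccc(O[Si](C)(C)C(C)(C)C)cc1
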